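**Retrosynthetic overview**

1. The target is 18-(5-formyl-1H-pyrrol-2-yl)octadecanenitrile. The chain is numbered from the nitrile carbon (C1) to the CH2 on pyrrole C5 (C18). There is no stereocentre, and the pyrrole ring is bought intact as pyrrole-2-carbaldehyde, so no ring is formed in the route.
2. Key disconnection, made last: C6–C7, by a nickel-hydride reductive hydroalkylation that joins the terminal alkene carbon of hex-5-enenitrile (C1–C6) to the primary iodide carbon C7 of 5-(12-iodododecyl)pyrrole-2-carbaldehyde. Neither partner is an organometallic reagent, and nothing is protected.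
3. Enabling feature: C6 and C7 are two unbranched, unfunctionalised CH2 groups of the (CH2)17 chain. C6 lies five carbons from the nitrile carbon, so it is the terminal =CH2 of the C5=C6 alkene of hex-5-enenitrile. C7 lies twelve CH2 from pyrrole C5, so it is the second terminus of 1,12-dibromododecane. Both are primary and remote from C≡N, N–H and CHO.
4. Earlier disconnection: pyrrole C5–C18, by Pd/norbornene C–H alkylation of pyrrole-2-carbaldehyde with 1,12-dibromododecane (C7–C18), followed by Br to I exchange.

Key step: step 3

**Route**

Step 1
Reactants: 1 1H-pyrrole-2-carbaldehyde; 2 1,12-dibromododecane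
Product: 3 5-(12-bromododecyl)-1H-pyrrole-2-carbaldehyde
Conditions: PdCl2(MeCN)2 (10 mol%), norbornene (2 equiv), KHCO3 (3 equiv), 2 (4 equiv), DMA, 90 °C
Reagents that add atoms: none
Why: Catellani-type Pd(II)/norbornene C–H alkylation of an NH-pyrrole carrying an electron-withdrawing group (N-palladation, aminopalladation of norbornene, C5–H palladation, oxidative addition of the primary bromide, reductive elimination, norbornene extrusion) should alkylate only C5, the free position next to N–H, while the fourfold excess of 2 keeps the second C–Br end intact and bicarbonate is too weak a base for N-alkylation.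

Step 2
Reactants: 3 5-(12-bromododecyl)-1H-pyrrole-2-carbaldehyde
Product: 4 5-(12-iodododecyl)-1H-pyrrole-2-carbaldehyde
Conditions: NaI (3 equiv), acetone, reflux, dark
Reagents that add atoms: sodium iodide, [Na+].[I-]
Why: Finkelstein reaction, an SN2 halide exchange at the primary bromide driven by precipitation of NaBr from acetone, to which the formyl group and the pyrrole N–H are inert.

Step 3
Reactants: 4 5-(12-iodododecyl)-1H-pyrrole-2-carbaldehyde; 5 hex-5-enenitrile
Product: 6 mycalenitrile 1
Conditions: NiBr2·diglyme (10 mol%), i-Pr-pybox (12 mol%), (EtO)2MeSiH (2.5 equiv), Na2CO3 (3 equiv), 5 (3 equiv), DMA, 25 °C, Ar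
Reagents that add atoms: none
Why: Silane and carbonate convert the pybox–nickel halide into a Ni–H species that inserts the terminal alkene of 5 in the anti-Markovnikov sense and so places nickel on the primary carbon C6, while iodide 4 is activated separately by halogen abstraction/single-electron transfer at low-valent nickel to the C7 radical, which is captured by the C6 alkylnickel before reductive elimination from Ni(III) forms the C6–C7 bond. The closest known reaction type is the Ni–H-catalysed reductive anti-Markovnikov hydroalkylation of unactivated terminal olefins with primary alkyl iodides using a nickel/pybox catalyst, a hydrosilane and carbonate in DMA. No ring is closed and no stereocentre is created. The step needs cross-selectivity, linear regioselectivity and chemoselectivity; cross-selectivity is built in because the two partners enter the cycle by different elementary steps (hydrometalation versus radical capture), and the excess of 5 traps Ni–H before it can reduce the C–I bond. Linear selectivity should be secured by the monosubstituted, unbiased C5=C6 alkene, whose primary alkylnickel is favoured and should be consumed at 25 °C before chain walking toward the distant nitrile can compete. The formyl group is a vinylogous formamide conjugated with the pyrrole nitrogen and hence a poor hydride acceptor, and N–H and C≡N are expected to be tolerated by this catalyst system, so the target should emerge unprotected.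

**Compound list**

1 | 1H-pyrrole-2-carbaldehyde | O=Cc1ccc[nH]1 | starting material
2 | 1,12-dibromododecane | BrCCCCCCCCCCCCBr | starting material
3 | 5-(12-bromododecyl)-1H-pyrrole-2-carbaldehyde | O=Cc1ccc(CCCCCCCCCCCCBr)[nH]1 | intermediate
4 | 5-(12-iodododecyl)-1H-pyrrole-2-carbaldehyde | O=Cc1ccc(CCCCCCCCCCCCI)[nH]1 | intermediate
5 | hex-5-enenitrile | C=CCCCC#N | starting material
6 | mycalenitrile 1, 18-(5-formyl-1H-pyrrol-2-yl)octadecanenitrile | N#CCCCCCCCCCCCCCCCCCc1ccc(C=O)[nH]1 | target

**Step count and risks**

Total step count: 3. Longest linear sequence: 3 steps (1 → 3 → 4 → 6).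

Steps most likely to fail:

Step 3. The formyl group may be reduced by silane (base- or Ni–H-mediated hydrosilylation), the C–I bond may be hydrodehalogenated, or Ni–H chain walking along 5 may give branched isomers. The fallback sets out from bromide 3 (bypassing step 2) together with 5 and comes back at 6. Hydroboration of 5 with 9-BBN-H (THF, 0 °C to rt; the nitrile should not be touched) should give 6-(9-borabicyclo[3.3.1]nonan-9-yl)hexanenitrile F1. This is then coupled with 3 in a B-alkyl Suzuki–Miyaura alkyl–alkyl coupling (Pd(OAc)2, PCy3, K3PO4·H2O, THF, rt) to give 6. No B–H or Si–H species meets the aldehyde, because the borane is fully alkylated before 3 is added.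

Step 1. N-alkylation of the pyrrole may compete, the dibromide may be captured at both ends, or C5–H palladation of the formyl-substituted pyrrole may be slow. The fallback sets out from 1 and comes back at 3. Condensation of 1 with aqueous dimethylamine/dimethylamine hydrochloride should give the 6-(dimethylamino)-1-azafulvene dimer F2. Lithiation with t-BuLi (2.2 equiv, THF, −15 °C) next to each ring nitrogen gives the 3,8-dilithio dimer F3, which is added inversely to a large excess of 2 (THF, −78 °C to rt) to give the 3,8-bis(12-bromododecyl) dimer F4. Buffered hydrolysis (AcOH/NaOAc, THF–H2O, 50 °C) keeps the liberated amine protonated and should release two molecules of 3.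

Step 2. Halide exchange may be incomplete, leaving a bromide/iodide mixture that cannot be separated, and intermolecular N-alkylation may set in on prolonged heating. The fallback sets out from 1 and comes back at 4. C–H alkylation of 1 under the conditions of step 1 with 12-bromododecan-1-ol (OCCCCCCCCCCCCBr) in place of 2 should give 5-(12-hydroxydodecyl)-1H-pyrrole-2-carbaldehyde F5. An Appel reaction (I2, PPh3, imidazole, CH2Cl2, 0 °C) then converts the primary alcohol directly into iodide 4, without a halide-exchange equilibrium.

**Further compounds**

F1 | step 3 | 6-(9-borabicyclo[3.3.1]nonan-9-yl)hexanenitrile | N#CCCCCCB1C2CCCC1CCC2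
F2 | step 1 | 5,10-bis(dimethylamino)-5,10-dihydrodipyrrolo[1,2-a:1',2'-d]pyrazine (6-(dimethylamino)-1-azafulvene dimer) | CN(C)C1c2cccn2C(N(C)C)c2cccn12
F3 | step 1 | 3,8-dilithio-5,10-bis(dimethylamino)-5,10-dihydrodipyrrolo[1,2-a:1',2'-d]pyrazine | CN(C)C1c2ccc([Li])n2C(N(C)C)c2ccc([Li])n12
F4 | step 1 | 3,8-bis(12-bromododecyl)-5,10-bis(dimethylamino)-5,10-dihydrodipyrrolo[1,2-a:1',2'-d]pyrazine | CN(C)C1c2ccc(CCCCCCCCCCCCBr)n2C(N(C)C)c2ccc(CCCCCCCCCCCCBr)n12
F5 | step 2 | 5-(12-hydroxydodecyl)-1H-pyrrole-2-carbaldehyde | O=Cc1ccc(CCCCCCCCCCCCO)[nH]1
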